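**Retrosynthetic overview**
- Target ← desilylation of its 12-O-silyl ether ← ten-membered ring closed last at C2–C3 by SmI2 pinacol coupling of a C2/C3 dialdehyde, acetylated in the same flask.
- cis-Fused 8,17-dihydroxy-γ-lactone ← methyl addition to a C17 α-keto lactone ← key C8–O bond: face-selective oxygenation of an isotetronate enolate formed by aldol union (C8–C9) with the cyclohexane aldehyde.
- Isotetronic acid (C3–C8, C17–C19) ← pyruvic acid + the lactol of 4-methyl-5,6-dihydro-2H-pyran-2-one, whose ring fixes the (Z)-C5=C6 alkene.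
- Cyclohexane aldehyde (C1, C10–C14) ← asymmetric Diels–Alder of a 1-amino-3-siloxypentadiene with ethyl 3-methyl-4-oxocrotonate, then epoxidation, kinetic protonation at C11, reductive opening and 1,3-anti reduction.
- Ring order: cyclohexane, then γ-lactone, then the ten-membered ring.

Assumption: briarane numbering with α/β descriptors (Me-15 = β) is used for every intermediate, and the organocatalyst of step 10 is taken to give the enantiomer drawn; its mirror-image form is equally available. In step 2 the organocatalyst enantiomer is chosen to deliver 7, both forms being available.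

**Route**

Step 1
Reactants: 1 (E)-4-(dimethylamino)but-3-en-2-one
Product: 3 (1E,3Z)-3-(tert-butyldimethylsilyloxy)-N,N-dimethylpenta-1,3-dien-1-amine, via ethyl enaminone 2 (not isolated)
Conditions: LiN(i-Pr)2, THF, −78 °C; MeI, −78 to 0 °C; then NaN(SiMe3)2, −78 °C; t-BuMe2SiCl, −78 to 0 °C
Reagents that add atoms: iodomethane, CI; tert-butyldimethylsilyl chloride, CC(C)(C)[Si](C)(C)Cl
Why: α′-Enolate methylation of the vinylogous amide followed by (Z)-selective enolisation and O-silylation (silyl enol ether formation) is the standard entry to 1-amino-3-siloxy dienes; no stereocentre is formed.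

Step 2
Reactants: 3 (1E,3Z)-3-(tert-butyldimethylsilyloxy)-N,N-dimethylpenta-1,3-dien-1-amine; 4 ethyl (E)-3-methyl-4-oxobut-2-enoate
Product: 7 ethyl (1S,2S,6S)-6-(diethoxymethyl)-2,6-dimethyl-3-oxocyclohex-4-ene-1-carboxylate, via endo cycloadduct 5 (not isolated), via enone aldehyde 6 (not isolated)
Conditions: the appropriate enantiomer of tetra(1-naphthyl)-TADDOL (20 mol%), toluene, −78 °C, 48 h; then HC(OEt)3, EtOH, camphorsulfonic acid (1.5 equiv), 0 °C to rt
Reagents that add atoms: triethyl orthoformate, CCOC(OCC)OCC; ethanol, CCO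
Why: Hydrogen-bond-catalysed endo Diels–Alder reaction joins C11–C10 and C14–C1 with the regiochemistry set by the amino group and the activated aldehyde, the (E)-dienophile fixes C2/C9 trans and the catalyst sets C1 and C10, after which acid hydrolyses the silyl enol ether, eliminates Me2NH and acetalises the neopentyl aldehyde (C11 settles trans to the ester and is corrected in step 4).

Step 3
Reactants: 7 ethyl (1S,2S,6S)-6-(diethoxymethyl)-2,6-dimethyl-3-oxocyclohex-4-ene-1-carboxylate
Product: 8 ethyl 5-(diethoxymethyl)-3,5-dimethyl-2-oxo-7-oxabicyclo[4.1.0]heptane-4-carboxylate (13α,14α-epoxide; 11α-Me)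
Conditions: t-BuOOH, DBU, CH2Cl2, 0 °C to rt
Reagents that add atoms: tert-butyl hydroperoxide, CC(C)(C)OO
Why: Weitz–Scheffer nucleophilic epoxidation, in which the peroxide anion adds to C14 anti to the pseudo-axial Me-15 on the adjacent quaternary carbon, so the C14 oxygen is α.

Step 4
Reactants: 8 ethyl 5-(diethoxymethyl)-3,5-dimethyl-2-oxo-7-oxabicyclo[4.1.0]heptane-4-carboxylate (11α-Me)
Product: 9 C11 epimer of 8 (11β-Me; cis to the C10 ester)
Conditions: LiN(SiMe3)2 (1.1 equiv), THF, −78 °C; then AcOH in THF, −78 °C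
Reagents that add atoms: none
Why: Enolisation is possible only toward C11, and kinetic protonation of the enolate occurs anti to the C10 ester (pseudo-axial in the enolate to escape A(1,2) strain), giving the contra-thermodynamic 11β-methyl epimer.

Step 5
Reactants: 9 epoxy ketone (11β-Me)
Product: 10 ethyl 6-(diethoxymethyl)-5-hydroxy-2,6-dimethyl-3-oxocyclohexane-1-carboxylate (14α-OH; 11β-Me)
Conditions: SmI2 (2.5 equiv), THF/MeOH, −90 °C, 10 min
Reagents that add atoms: none
Why: Single-electron reductive cleavage of the Cα–O bond of the α,β-epoxy ketone (Molander conditions) gives the β-hydroxy ketone with the C14 configuration of the epoxide and leaves ester, acetal and C11 untouched.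

Step 6
Reactants: 10 β-hydroxy ketone
Product: 11 ethyl 6-(diethoxymethyl)-3,5-dihydroxy-2,6-dimethylcyclohexane-1-carboxylate (12β-OH; 14α-OH)
Conditions: Me4NBH(OAc)3, MeCN/AcOH (1:1), −30 °C
Reagents that add atoms: none
Why: Evans–Saksena reduction, in which the C14 hydroxyl binds the triacetoxyborohydride and delivers hydride to the α face of C12, gives the 1,3-anti diol.

Step 7
Reactants: 11 diol
Product: 12 ethyl 3-(tert-butyldimethylsilyloxy)-6-(diethoxymethyl)-5-hydroxy-2,6-dimethylcyclohexane-1-carboxylate (12β-OTBS; 14α-OH)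
Conditions: t-BuMe2SiCl (1.1 equiv), imidazole, DMF, 0 °C to rt
Reagents that add atoms: tert-butyldimethylsilyl chloride, CC(C)(C)[Si](C)(C)Cl
Why: Sterically controlled silylation, since the 12-hydroxyl is an ordinary secondary alcohol whereas the 14-hydroxyl is neopentyl and stays free.

Step 8
Reactants: 12 silyl ether ester
Product: 13 3-(tert-butyldimethylsilyloxy)-6-(diethoxymethyl)-5-hydroxy-2,6-dimethylcyclohexane-1-carbaldehyde (C9 aldehyde; ring configuration as in 12)
Conditions: i-Bu2AlH (2.2 equiv), CH2Cl2, −78 °C; aq. KNaC4H4O6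
Reagents that add atoms: none
Why: Partial ester reduction with i-Bu2AlH stops at the aluminium hemiacetal at low temperature and releases the aldehyde on work-up without touching a stereocentre.

Step 9
Reactants: 14 4-methyl-5,6-dihydro-2H-pyran-2-one
Product: 15 4-methyl-5,6-dihydro-2H-pyran-2-ol (lactol; ring–chain tautomer of (Z)-5-hydroxy-3-methylpent-2-enal)
Conditions: i-Bu2AlH (1.05 equiv), CH2Cl2, −78 °C; aq. KNaC4H4O6
Reagents that add atoms: none
Why: 1,2-Half-reduction of the unsaturated δ-lactone gives the lactol, and the ring guarantees the (Z) trisubstituted alkene that becomes C5=C6.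

Step 10
Reactants: 15 4-methyl-5,6-dihydro-2H-pyran-2-ol; 16 pyruvic acid
Product: 17 (S)-3-hydroxy-5-[(Z)-4-hydroxy-2-methylbut-1-en-1-yl]furan-2(5H)-one
Conditions: (S)-2-(pyrrolidin-2-yl)-1H-benzimidazole (20 mol%), CF3CO2H (20 mol%), THF, 0 °C to rt; 16 added over 12 h to 15 (3 equiv)
Reagents that add atoms: none
Why: Enamine-catalysed direct cross-aldol of pyruvic acid with the open hydroxy-enal form of 15, then spontaneous lactonisation and enolisation, gives the isotetronic acid with C7 set by the catalyst, slow addition suppressing pyruvate self-aldol.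

Step 11
Reactants: 13 cyclohexane C9 aldehyde; 17 (S)-isotetronic acid
Product: 19 α-keto lactone (C17 ketone; 7β-H; 8β-OH; 9α-OH; free C3 primary OH and 14α-OH; 12β-OTBS; C2 diethyl acetal), via aldol adduct 18 (not isolated)
Conditions: LiN(SiMe3)2 (1.15 equiv on 17), THF, −78 °C; 13, −78 to −30 °C; then 2-(phenylsulfonyl)-3-phenyloxaziridine, −78 °C; AcOH
Reagents that add atoms: 2-(phenylsulfonyl)-3-phenyloxaziridine, O=S(=O)(N1OC1c1ccccc1)c1ccccc1
Why: Proposed new method: tandem aldol–enolate oxygenation of an isotetronate, in which the lithium enolate of 17 adds through C8 to the aldehyde under Felkin–Anh control (anti to quaternary C1, giving 9α-O), the aldolate is reprotonated internally by the acidic C8–H to give a new tetrasubstituted enolate whose O17–Li···O9–H chelate holds the cyclohexyl group on the face of the C7 side chain, and the N-sulfonyloxaziridine then transfers oxygen to C8 from the open face cis to H-7, forming the 8β tertiary C–O bond that defines the cis lactone fusion; the closest known reactions are Davis oxaziridine α-hydroxylation of β-dicarbonyl enolates and Rubottom oxidation, neither shown on 4-substituted isotetronates or in relay with an aldol step.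

Step 12
Reactants: 19 α-keto lactone
Product: 20 dihydroxy lactone (17α-OH; 18β-Me; otherwise as 19)
Conditions: MeMgBr (6 equiv), THF, −78 °C; AcOH, −78 °C
Reagents that add atoms: methylmagnesium bromide, C[Mg]Br
Why: Chemoselective Grignard addition to the highly electrophilic α-keto lactone ketone, with methyl entering anti to the C9 and C6 substituents (cis to the 8-hydroxyl), sets C17.

Step 13
Reactants: 20 dihydroxy lactone with primary C3 alcohol
Product: 22 bis(diethyl acetal) (C2 and C3 both CH(OEt)2; free 8-, 9-, 14- and 17-OH), via C3 aldehyde 21 (not isolated)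
Conditions: Cu(MeCN)4OTf (5 mol%), 2,2′-bipyridine, TEMPO, N-methylimidazole, air, MeCN, rt; silica plug; then EtOH, PPTS, 3 Å sieves, rt
Reagents that add atoms: ethanol, CCO
Why: Aerobic copper/TEMPO (Stahl) oxidation with monovalent copper is selective for the primary alcohol, and the sensitive (Z)-β,γ-unsaturated aldehyde is masked at once by acid-catalysed acetalisation.

Step 14
Reactants: 22 bis(diethyl acetal)
Product: 23 9,14-diacetate of 22
Conditions: Ac2O, pyridine, DMAP (0.2 equiv), CH2Cl2, 0 °C to rt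
Reagents that add atoms: acetic anhydride, CC(=O)OC(C)=O
Why: DMAP-catalysed acylation esterifies the two secondary hydroxyls and leaves the tertiary 8- and 17-hydroxyls, which also prevents lactol formation between O9 and the C2 aldehyde later.

Step 15
Reactants: 23 diacetate bis(acetal)
Product: 24 C2/C3 dialdehyde (9α,14α-diacetate; 8β,17α-diol; 12β-OTBS)
Conditions: Amberlyst-15, acetone/H2O (20:1), rt
Reagents that add atoms: water, O
Why: Mild heterogeneous acid-catalysed acetal hydrolysis frees both aldehydes without cleaving the secondary silyl ether or isomerising the β,γ-unsaturated aldehyde.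

Step 16
Reactants: 24 dialdehyde
Product: 26 12-O-(tert-butyldimethylsilyl) derivative of the target, via macrocyclic diol 25 (not isolated)
Conditions: SmI2 (3 equiv), THF (2 mM), −78 °C to rt; then Ac2O, pyridine, DMAP, rt
Reagents that add atoms: acetic anhydride, CC(=O)OC(C)=O
Why: Intramolecular SmI2 pinacol coupling at high dilution closes the ten-membered ring through a samarium-bridged ketyl–aldehyde pair, expected to give the cis (erythro) diol on the face syn to Me-15 (2β,3β), and the samarium diolate is acetylated in the same flask.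

Step 17
Reactants: 26 12-O-(tert-butyldimethylsilyl) derivative of the target
Product: 27 target
Conditions: HF·pyridine, pyridine, THF, 0 °C to rt
Reagents that add atoms: none
Why: Fluoride-mediated desilylation of the secondary silyl ether leaves acetates, lactone and tertiary alcohols intact.

**Compound list**
1 | (E)-4-(dimethylamino)but-3-en-2-one | CC(=O)/C=C/N(C)C | starting material
2 | (E)-1-(dimethylamino)pent-1-en-3-one | CCC(=O)/C=C/N(C)C | intermediate
3 | (1E,3Z)-3-(tert-butyldimethylsilyloxy)-N,N-dimethylpenta-1,3-dien-1-amine | C/C=C(O[Si](C)(C)C(C)(C)C)/C=C/N(C)C | intermediate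
4 | ethyl (E)-3-methyl-4-oxobut-2-enoate | CCOC(=O)/C=C(\C)C=O | starting material
5 | endo cycloadduct, ethyl 3-(tert-butyldimethylsilyloxy)-5-(dimethylamino)-6-formyl-2,6-dimethylcyclohex-3-ene-1-carboxylate (15-Me β, CHO α, 10α-H, 11α-Me, 14α-NMe2) | CCOC(=O)[C@H]1[C@H](C)C(O[Si](C)(C)C(C)(C)C)=C[C@H](N(C)C)[C@]1(C)C=O | intermediate
6 | ethyl 6-formyl-2,6-dimethyl-3-oxocyclohex-4-ene-1-carboxylate (configuration as 7) | CCOC(=O)[C@H]1[C@H](C)C(=O)C=C[C@]1(C)C=O | intermediate
7 | ethyl (1S,2S,6S)-6-(diethoxymethyl)-2,6-dimethyl-3-oxocyclohex-4-ene-1-carboxylate | CCOC(=O)[C@H]1[C@H](C)C(=O)C=C[C@]1(C)C(OCC)OCC | intermediate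
8 | ethyl 5-(diethoxymethyl)-3,5-dimethyl-2-oxo-7-oxabicyclo[4.1.0]heptane-4-carboxylate (13α,14α-epoxide, 11α-Me) | CCOC(=O)[C@H]1[C@H](C)C(=O)[C@@H]2O[C@@H]2[C@]1(C)C(OCC)OCC | intermediate
9 | C11 epimer of 8 (11β-Me, cis to the ester) | CCOC(=O)[C@H]1[C@@H](C)C(=O)[C@@H]2O[C@@H]2[C@]1(C)C(OCC)OCC | intermediate
10 | ethyl 6-(diethoxymethyl)-5-hydroxy-2,6-dimethyl-3-oxocyclohexane-1-carboxylate (14α-OH, 11β-Me) | CCOC(=O)[C@H]1[C@@H](C)C(=O)C[C@H](O)[C@]1(C)C(OCC)OCC | intermediate
11 | ethyl 6-(diethoxymethyl)-3,5-dihydroxy-2,6-dimethylcyclohexane-1-carboxylate (12β-OH, 14α-OH) | CCOC(=O)[C@H]1[C@@H](C)[C@@H](O)C[C@H](O)[C@]1(C)C(OCC)OCC | intermediate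
12 | 12-O-tert-butyldimethylsilyl ether of 11 | CCOC(=O)[C@H]1[C@@H](C)[C@@H](O[Si](C)(C)C(C)(C)C)C[C@H](O)[C@]1(C)C(OCC)OCC | intermediate
13 | 3-(tert-butyldimethylsilyloxy)-6-(diethoxymethyl)-5-hydroxy-2,6-dimethylcyclohexane-1-carbaldehyde (C9 aldehyde, ring configuration as 12) | O=C[C@H]1[C@@H](C)[C@@H](O[Si](C)(C)C(C)(C)C)C[C@H](O)[C@]1(C)C(OCC)OCC | intermediate
14 | 4-methyl-5,6-dihydro-2H-pyran-2-one | CC1=CC(=O)OCC1 | starting material
15 | 4-methyl-5,6-dihydro-2H-pyran-2-ol (lactol, both anomers) | CC1=CC(O)OCC1 | intermediate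
16 | pyruvic acid | CC(=O)C(O)=O | starting material
17 | (S)-3-hydroxy-5-[(Z)-4-hydroxy-2-methylbut-1-en-1-yl]furan-2(5H)-one | OCC/C(C)=C\[C@@H]1OC(=O)C(O)=C1 | intermediate
18 | aldol adduct: 17 carrying at C8 the 9α-hydroxy-cyclohexylmethyl unit of 13 (enol form) | OCC/C(C)=C\[C@@H]1OC(=O)C(O)=C1[C@H](O)[C@H]2[C@@H](C)[C@@H](O[Si](C)(C)C(C)(C)C)C[C@H](O)[C@]2(C)C(OCC)OCC | intermediate
19 | α-keto lactone (C17 ketone, 7β-H, 8β-OH, 9α-OH) | OCC/C(C)=C\[C@@H]1OC(=O)C(=O)[C@]1(O)[C@H](O)[C@H]2[C@@H](C)[C@@H](O[Si](C)(C)C(C)(C)C)C[C@H](O)[C@]2(C)C(OCC)OCC | intermediate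
20 | dihydroxy lactone (8β-OH, 17α-OH, 18β-Me, 9α-OH) | OCC/C(C)=C\[C@@H]1OC(=O)[C@](C)(O)[C@]1(O)[C@H](O)[C@H]2[C@@H](C)[C@@H](O[Si](C)(C)C(C)(C)C)C[C@H](O)[C@]2(C)C(OCC)OCC | intermediate
21 | C3 aldehyde of 20 | O=CC/C(C)=C\[C@@H]1OC(=O)[C@](C)(O)[C@]1(O)[C@H](O)[C@H]2[C@@H](C)[C@@H](O[Si](C)(C)C(C)(C)C)C[C@H](O)[C@]2(C)C(OCC)OCC | intermediate
22 | C2,C3-bis(diethyl acetal) | CCOC(OCC)C/C(C)=C\[C@@H]1OC(=O)[C@](C)(O)[C@]1(O)[C@H](O)[C@H]2[C@@H](C)[C@@H](O[Si](C)(C)C(C)(C)C)C[C@H](O)[C@]2(C)C(OCC)OCC | intermediate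
23 | 9α,14α-diacetate of 22 | CCOC(OCC)C/C(C)=C\[C@@H]1OC(=O)[C@](C)(O)[C@]1(O)[C@H](OC(C)=O)[C@H]2[C@@H](C)[C@@H](O[Si](C)(C)C(C)(C)C)C[C@H](OC(C)=O)[C@]2(C)C(OCC)OCC | intermediate
24 | C2/C3 dialdehyde | O=CC/C(C)=C\[C@@H]1OC(=O)[C@](C)(O)[C@]1(O)[C@H](OC(C)=O)[C@H]2[C@@H](C)[C@@H](O[Si](C)(C)C(C)(C)C)C[C@H](OC(C)=O)[C@]2(C)C=O | intermediate
25 | macrocyclic 2β,3β-diol | O[C@H]1C/C(C)=C\[C@@H]2OC(=O)[C@](C)(O)[C@]2(O)[C@H](OC(C)=O)[C@H]2[C@@H](C)[C@@H](O[Si](C)(C)C(C)(C)C)C[C@H](OC(C)=O)[C@]2(C)[C@H]1O | intermediate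
26 | 12-O-(tert-butyldimethylsilyl) derivative of the target | CC(=O)O[C@H]1C/C(C)=C\[C@@H]2OC(=O)[C@](C)(O)[C@]2(O)[C@H](OC(C)=O)[C@H]2[C@@H](C)[C@@H](O[Si](C)(C)C(C)(C)C)C[C@H](OC(C)=O)[C@]2(C)[C@H]1OC(C)=O | intermediate
27 | target | CC(=O)O[C@H]1C/C(C)=C\[C@@H]2OC(=O)[C@](C)(O)[C@]2(O)[C@H](OC(C)=O)[C@H]2[C@@H](C)[C@@H](O)C[C@H](OC(C)=O)[C@]2(C)[C@H]1OC(C)=O | target

**Step count**
Total: 17 steps. Longest linear sequence: 15 (steps 1–8 and 11–17).

**Three steps most likely to fail**

Step 10 (asymmetric aldol–lactonisation). Pyruvate self-aldol and the low free-aldehyde content of the lactol may erode yield and enantioselectivity. The fallback sets out from 15 and comes back at 19. Lactol 15 is condensed with oxaloacetic acid (Et3N, THF/H2O, then dilute HCl), a known decarboxylative aldol–lactonisation, to give the racemic isotetronic acid F1. F1 is used in step 11 in place of 17. Because C9 is controlled by the aldehyde partner, the two enantiomers of F1 give 19 and the 7-epi series F2, which are separated by chromatography; 19 rejoins the route and F2 is discarded.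

Step 11 (proposed tandem aldol–oxygenation). The stabilised enolate may add sluggishly to the hindered aldehyde, or the oxaziridine may show poor facial selectivity. The fallback uses known reactions, sets out from 17 and 13 and comes back at 19. Acid 17 is silylated (Me3SiCl, Et3N) to the bis(trimethylsilyl) derivative F3. BF3·OEt2-promoted Mukaiyama aldol addition of F3 to 13 at −78 °C (Felkin–Anh; the hindered acetal is tolerated) and aqueous work-up give 18, now isolated. Titration of 18 with dimethyldioxirane in acetone at −78 °C (Rubottom-type enol oxidation) gives 19. The O9–H···O17 hydrogen bond holds the same rotamer, and the enol is oxidised much faster than the acyloxy-deactivated C5=C6 alkene.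

Step 16 (pinacol macrocyclisation). Ten-membered ring closure, the cis/β outcome at C2/C3 and partial masking of the C2 aldehyde as a hemiacetal with the 8-hydroxyl are all uncertain. The fallback sets out from 24 and comes back at 25. Both aldehydes are methylenated (Zn, CH2Br2, TiCl4) to the diene F4. Ring-closing metathesis with the second-generation Grubbs catalyst RuCl2(=CHPh)(PCy3)(H2IMes) (toluene, 80 °C, 1 mM) gives the ten-membered (Z)-2,3-alkene F5, the Z geometry being enforced by ring size. Dihydroxylation with catalytic OsO4 and N-methylmorpholine N-oxide then gives the cis diol 25, which is acetylated as in the second stage of step 16 to 26. The C5=C6 alkene is deactivated by the allylic lactone oxygen, so C2=C3 should react first, but the β-face preference is unproven.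

**Further compounds**
F1 | step 10 | racemic 3-hydroxy-5-[(Z)-4-hydroxy-2-methylbut-1-en-1-yl]furan-2(5H)-one | OCC/C(C)=C\C1OC(=O)C(O)=C1
F2 | step 10 | 7-epi series of 19 (7α-H; C8 epimers) | OCC/C(C)=C\[C@H]1OC(=O)C(=O)C1(O)[C@H](O)[C@H]2[C@@H](C)[C@@H](O[Si](C)(C)C(C)(C)C)C[C@H](O)[C@]2(C)C(OCC)OCC
F3 | step 11 | (S)-5-[(Z)-2-methyl-4-(trimethylsilyloxy)but-1-en-1-yl]-3-(trimethylsilyloxy)furan-2(5H)-one | C[Si](C)(C)OCC/C(C)=C\[C@@H]1OC(=O)C(O[Si](C)(C)C)=C1
F4 | step 16 | bis-methylenated 24 (C2 and C3 vinyl groups) | C=CC/C(C)=C\[C@@H]1OC(=O)[C@](C)(O)[C@]1(O)[C@H](OC(C)=O)[C@H]2[C@@H](C)[C@@H](O[Si](C)(C)C(C)(C)C)C[C@H](OC(C)=O)[C@]2(C)C=C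
F5 | step 16 | ten-membered (2Z,5Z)-diene, 2,3-dideoxy-2,3-didehydro analogue of 25 | C/1=C/C/C(C)=C\[C@@H]2OC(=O)[C@](C)(O)[C@]2(O)[C@H](OC(C)=O)[C@H]2[C@@H](C)[C@@H](O[Si](C)(C)C(C)(C)C)C[C@H](OC(C)=O)[C@@]21C
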